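Everything hinges on disconnecting the O4–C3 bond of the 1,4-benzodioxane (O1, C2 aryl, C3 methyl, O4, C4a, C5 methoxy, C7 propenyl, C8a). The key step exploits the fact that the C3(CH3)–O4 unit is what a vinyl group on C2 becomes when the C4a hydroxyl adds to its inner carbon. A single iodine-triggered 6-exo closure makes the O4–C3 bond, the dioxane ring and the C3 stereocentre, trans to the C2 aryl group installed beforehand by iridium-catalysed allylic etherification. The precursor is an (S)-1-arylallyl aryl ether with a free C4a hydroxyl, a deactivating C7 formyl group ready for direct olefination, and a pivalate on the syringyl oxygen.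

Key step: step 7

Remarks on the chemistry (assumptions):
- Descriptors: the target is (2R,3R) with the C2 aryl and C3 methyl groups trans. The iodomethyl intermediate with the same spatial arrangement is (2R,3S) because CH2I outranks C2. The open-chain ether is (S) because the aryl group outranks vinyl. No structure needed correcting.
- C7 carries a formyl group from the start. It blocks and deactivates ring A (the benzo ring) in the key step and is olefinated directly, so no hydride reagent meets the aryl pivalate before the last step.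
- The (Sa,Sc,Sc) enantiomer of the binaphthol-derived N,N-bis(1-phenylethyl)phosphoramidite is assumed to give the (S) ether, by analogy with the sense of attack established for cinnamyl carbonates. Should a trial run show the opposite sense, the mirror-image ligand is used and nothing else changes.
- Both starting materials (3,4-dihydroxy-5-methoxybenzaldehyde and sinapic acid) are taken as commercial.

Step 1
Reactants: 1 3,4-dihydroxy-5-methoxybenzaldehyde
Product: 2 3-hydroxy-5-methoxy-4-(methoxymethoxy)benzaldehyde
Conditions: MOMCl (1.05 equiv), K2CO3 (1.05 equiv), acetone, 0 °C → rt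
Reagents that add atoms: chloromethyl methyl ether, COCCl
Why: Williamson-type O-alkylation in which the 4-hydroxyl, para to the formyl group, is the more acidic phenol and is therefore ionised and alkylated selectively by one equivalent of weak base, as is known for 3,4-dihydroxybenzaldehydes.

Step 2
Reactants: 3 sinapic acid, (E)-3-(4-hydroxy-3,5-dimethoxyphenyl)prop-2-enoic acid
Product: 5 (E)-3-[3,5-dimethoxy-4-(pivaloyloxy)phenyl]prop-2-enoic acid, via mixed pivalic anhydride 4 (not isolated)
Conditions: PivCl (2.4 equiv), Et3N, DMAP (cat.), CH2Cl2, 0 °C → rt; then H2O, THF, rt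
Reagents that add atoms: pivaloyl chloride, CC(C)(C)C(=O)Cl
Why: DMAP-catalysed acylation of the hindered syringyl phenol, in which the carboxyl group is acylated too and the resulting mixed anhydride 4 is hydrolysed by water at its less hindered cinnamoyl carbonyl, while the doubly ortho-substituted aryl pivalate stays.

Step 3
Reactants: 5 (E)-3-[3,5-dimethoxy-4-(pivaloyloxy)phenyl]prop-2-enoic acid
Product: 7 4-[(E)-3-hydroxyprop-1-en-1-yl]-2,6-dimethoxyphenyl pivalate, via acid chloride 6 (not isolated)
Conditions: (COCl)2, DMF (cat.), CH2Cl2, rt; evaporate; NaBH4, EtOAc, 0 °C → rt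
Reagents that add atoms: none
Why: Acid chloride formation followed by borohydride reduction is the established way from 4-O-acylated hydroxycinnamic acids to the cinnamyl alcohols, since hydride attacks the acyl chloride far faster than the hindered aryl ester and leaves the E alkene untouched.

Step 4
Reactants: 7 4-[(E)-3-hydroxyprop-1-en-1-yl]-2,6-dimethoxyphenyl pivalate
Product: 8 (E)-3-[3,5-dimethoxy-4-(pivaloyloxy)phenyl]allyl methyl carbonate
Conditions: ClCO2Me, pyridine, CH2Cl2, 0 °C
Reagents that add atoms: methyl chloroformate, COC(=O)Cl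
Why: Routine acylation of a primary allylic alcohol with a chloroformate, which installs the carbonate leaving group needed for allyl–metal ionisation.

Step 5
Reactants: 2 3-hydroxy-5-methoxy-4-(methoxymethoxy)benzaldehyde; 8 (E)-3-[3,5-dimethoxy-4-(pivaloyloxy)phenyl]allyl methyl carbonate
Product: 10 4-{(1S)-1-[5-formyl-3-methoxy-2-(methoxymethoxy)phenoxy]prop-2-en-1-yl}-2,6-dimethoxyphenyl pivalate, via sodium phenoxide 9 (not isolated)
Conditions: 2 (1.5 equiv), NaH (0.6 equiv), THF, 0 °C; then 8 (1.0 equiv), [Ir(cod)Cl]2 (2 mol %), (Sa,Sc,Sc)-phosphoramidite (4 mol %), THF, rt → 50 °C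
Reagents that add atoms: none
Why: Iridium-catalysed asymmetric allylic etherification (Tsuji–Trost-type substitution through an allyl complex of the cyclometalated monovalent-iridium phosphoramidite catalyst), in which phenoxide 9 attacks the aryl-substituted allyl terminus to give the branched ether and the ligand fixes the C2 centre as (S), while the excess free phenol 2 quenches the methoxide released from the carbonate so that the aryl pivalate is spared.

Step 6
Reactants: 10 4-{(1S)-1-[5-formyl-3-methoxy-2-(methoxymethoxy)phenoxy]prop-2-en-1-yl}-2,6-dimethoxyphenyl pivalate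
Product: 12 4-[(1S)-1-(5-formyl-2-hydroxy-3-methoxyphenoxy)prop-2-en-1-yl]-2,6-dimethoxyphenyl pivalate (= 3-{(1S)-1-[3,5-dimethoxy-4-(pivaloyloxy)phenyl]allyloxy}-4-hydroxy-5-methoxybenzaldehyde), via trimethylsilyl ether 11 (not isolated)
Conditions: Me3SiOTf (2 equiv), 2,2′-bipyridyl (3 equiv), MeCN, 0 °C → rt; then H2O
Reagents that add atoms: none
Why: Silyl triflate/2,2′-bipyridyl cleavage of an aromatic MOM ether, in which the bipyridyl-buffered silyl electrophile activates only the acetal, converts it into the aryl silyl ether 11 and water then frees the phenol, so that no free Brønsted acid meets the ionisable 1-arylallyl aryl ether, the aryl pivalate or the aldehyde.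

Step 7
Reactants: 12 4-[(1S)-1-(5-formyl-2-hydroxy-3-methoxyphenoxy)prop-2-en-1-yl]-2,6-dimethoxyphenyl pivalate
Product: 13 4-[(2R,3S)-7-formyl-3-(iodomethyl)-5-methoxy-2,3-dihydro-1,4-benzodioxin-2-yl]-2,6-dimethoxyphenyl pivalate (trans)
Conditions: NIS (1.2 equiv), NaHCO3 (2 equiv), MeCN, −20 → 0 °C, dark
Reagents that add atoms: N-iodosuccinimide, O=C1CCC(=O)N1I
Why: NIS forms an iodonium ion reversibly on the vinyl group and the C4a phenol (partly as phenoxide under NaHCO3) opens it anti at the internal carbon, which forms O4–C3 and leaves the terminal carbon as CH2I. The closest known reaction type is the iodoetherification (halocycloetherification) of alkenyl phenols. The dioxane ring closes in the 6-exo-trig mode, the 7-endo alternative requiring attack at the primary carbon. The new C3 stereocentre is controlled by the existing C2 stereocentre: in the chair-like transition state the C2 aryl group and the iodonium-bearing carbon should both sit pseudo-equatorial, so CH2I is expected trans to the aryl group, which is also the more stable arrangement. The step needs exo/Markovnikov regioselectivity, chemoselectivity over arene iodination and an intact C2 centre: the first follows from the tether length, the second from the formyl group blocking the position para to the phenol (both ortho positions are substituted) and from the pivaloyloxy group deactivating ring C, and the third from the pivalate and the buffered medium, which disfavour ionisation of the benzylic C2–O1 bond.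

Step 8
Reactants: 13 4-[(2R,3S)-7-formyl-3-(iodomethyl)-5-methoxy-2,3-dihydro-1,4-benzodioxin-2-yl]-2,6-dimethoxyphenyl pivalate
Product: 14 4-[(2R,3R)-7-formyl-5-methoxy-3-methyl-2,3-dihydro-1,4-benzodioxin-2-yl]-2,6-dimethoxyphenyl pivalate
Conditions: Bu3SnH (1.2 equiv), Et3B (0.2 equiv), air, toluene, 0 °C → rt
Reagents that add atoms: none
Why: Radical-chain tin hydride reduction of a primary alkyl iodide, in which the low temperature and high Bu3SnH concentration should trap the primary radical before the β-aryloxy bond can fragment; C2 and C3 are not touched, and the C3 descriptor changes from S to R only because CH3 ranks below C2.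

Step 9
Reactants: 14 4-[(2R,3R)-7-formyl-5-methoxy-3-methyl-2,3-dihydro-1,4-benzodioxin-2-yl]-2,6-dimethoxyphenyl pivalate
Product: 15 2,6-dimethoxy-4-{(2R,3R)-5-methoxy-3-methyl-7-[(E)-prop-1-en-1-yl]-2,3-dihydro-1,4-benzodioxin-2-yl}phenyl pivalate
Conditions: CrCl2 (8 equiv), CH3CHI2 (2 equiv), THF, rt
Reagents that add atoms: 1,1-diiodoethane, CC(I)I
Why: Takai olefination, in which the geminal dichromium reagent formed from CH3CHI2 and divalent chromium adds to the aryl aldehyde and eliminates to the E alkene, and which, being weakly basic and non-nucleophilic towards esters, should leave the aryl pivalate and the benzylic ethers alone.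

Step 10
Reactants: 15 2,6-dimethoxy-4-{(2R,3R)-5-methoxy-3-methyl-7-[(E)-prop-1-en-1-yl]-2,3-dihydro-1,4-benzodioxin-2-yl}phenyl pivalate
Product: 16 2,6-dimethoxy-4-{(2R,3R)-5-methoxy-3-methyl-7-[(E)-prop-1-en-1-yl]-2,3-dihydro-1,4-benzodioxin-2-yl}phenol (CNP0227775.1)
Conditions: i-Bu2AlH (2.5 equiv), CH2Cl2, −78 → 0 °C; aq KNaC4H4O6
Reagents that add atoms: none
Why: Reductive cleavage of the aryl ester by the aluminium hydride at low temperature (the pivaloyl group leaves as neopentyl alcohol) under non-basic conditions, so that the 4-hydroxybenzyl aryl ether at C2 is not opened through a quinone methide and the propenyl group and ethers stay inert.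

Compound list
1 | 3,4-dihydroxy-5-methoxybenzaldehyde | COc1cc(C=O)cc(O)c1O | starting material
2 | 3-hydroxy-5-methoxy-4-(methoxymethoxy)benzaldehyde | COCOc1c(O)cc(C=O)cc1OC | intermediate
3 | sinapic acid, (E)-3-(4-hydroxy-3,5-dimethoxyphenyl)prop-2-enoic acid | COc1cc(/C=C/C(=O)O)cc(OC)c1O | starting material
4 | (E)-3-[3,5-dimethoxy-4-(pivaloyloxy)phenyl]prop-2-enoic pivalic anhydride (formed in the flask) | COc1cc(/C=C/C(=O)OC(=O)C(C)(C)C)cc(OC)c1OC(=O)C(C)(C)C | intermediate
5 | (E)-3-[3,5-dimethoxy-4-(pivaloyloxy)phenyl]prop-2-enoic acid | COc1cc(/C=C/C(=O)O)cc(OC)c1OC(=O)C(C)(C)C | intermediate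
6 | (E)-3-[3,5-dimethoxy-4-(pivaloyloxy)phenyl]prop-2-enoyl chloride (formed in the flask) | COc1cc(/C=C/C(=O)Cl)cc(OC)c1OC(=O)C(C)(C)C | intermediate
7 | 4-[(E)-3-hydroxyprop-1-en-1-yl]-2,6-dimethoxyphenyl pivalate | COc1cc(/C=C/CO)cc(OC)c1OC(=O)C(C)(C)C | intermediate
8 | (E)-3-[3,5-dimethoxy-4-(pivaloyloxy)phenyl]allyl methyl carbonate | COC(=O)OC/C=C/c1cc(OC)c(OC(=O)C(C)(C)C)c(OC)c1 | intermediate
9 | sodium 5-formyl-3-methoxy-2-(methoxymethoxy)phenolate (formed in the flask) | COCOc1c([O-])cc(C=O)cc1OC.[Na+] | intermediate
10 | 4-{(1S)-1-[5-formyl-3-methoxy-2-(methoxymethoxy)phenoxy]prop-2-en-1-yl}-2,6-dimethoxyphenyl pivalate | COCOc1c(OC)cc(C=O)cc1O[C@H](c1cc(OC)c(OC(=O)C(C)(C)C)c(OC)c1)C=C | intermediate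
11 | 4-{(1S)-1-[5-formyl-3-methoxy-2-(trimethylsilyloxy)phenoxy]prop-2-en-1-yl}-2,6-dimethoxyphenyl pivalate (formed in the flask) | C[Si](C)(C)Oc1c(OC)cc(C=O)cc1O[C@H](c1cc(OC)c(OC(=O)C(C)(C)C)c(OC)c1)C=C | intermediate
12 | 4-[(1S)-1-(5-formyl-2-hydroxy-3-methoxyphenoxy)prop-2-en-1-yl]-2,6-dimethoxyphenyl pivalate (key-step precursor) | COc1cc(C=O)cc(O[C@H](c2cc(OC)c(OC(=O)C(C)(C)C)c(OC)c2)C=C)c1O | intermediate
13 | 4-[(2R,3S)-7-formyl-3-(iodomethyl)-5-methoxy-2,3-dihydro-1,4-benzodioxin-2-yl]-2,6-dimethoxyphenyl pivalate (key-step product, trans) | O=Cc1cc(OC)c2c(c1)O[C@H](c1cc(OC)c(OC(=O)C(C)(C)C)c(OC)c1)[C@@H](CI)O2 | intermediate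
14 | 4-[(2R,3R)-7-formyl-5-methoxy-3-methyl-2,3-dihydro-1,4-benzodioxin-2-yl]-2,6-dimethoxyphenyl pivalate | O=Cc1cc(OC)c2c(c1)O[C@H](c1cc(OC)c(OC(=O)C(C)(C)C)c(OC)c1)[C@@H](C)O2 | intermediate
15 | 2,6-dimethoxy-4-{(2R,3R)-5-methoxy-3-methyl-7-[(E)-prop-1-en-1-yl]-2,3-dihydro-1,4-benzodioxin-2-yl}phenyl pivalate | C/C=C/c1cc(OC)c2c(c1)O[C@H](c1cc(OC)c(OC(=O)C(C)(C)C)c(OC)c1)[C@@H](C)O2 | intermediate
16 | 2,6-dimethoxy-4-{(2R,3R)-5-methoxy-3-methyl-7-[(E)-prop-1-en-1-yl]-2,3-dihydro-1,4-benzodioxin-2-yl}phenol | C/C=C/c1cc(OC)c2c(c1)O[C@H](c1cc(OC)c(O)c(OC)c1)[C@@H](C)O2 | target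

Total step count: 10. Longest linear sequence: 9 steps (from 3 through steps 2 to 10).

Steps most likely to fail

Step 7 (key step). The kinetic ring closure may discriminate the two alkene faces poorly, so that cis and trans isomers at C3 form together, or electrophilic iodination of ring C may compete. The fallback sets out from 12 and replaces iodine by selenium. N-(phenylseleno)phthalimide with catalytic camphorsulfonic acid in CH2Cl2 at rt closes the same ring reversibly, so the product can settle to the more stable trans isomer, and this electrophile does not substitute arenes. The product is 4-[(2R,3S)-7-formyl-5-methoxy-3-[(phenylselanyl)methyl]-2,3-dihydro-1,4-benzodioxin-2-yl]-2,6-dimethoxyphenyl pivalate F3. Bu3SnH/AIBN in toluene at 100 °C then cleaves the C–Se bond, and the sequence comes back at 14, passing over 13.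

Step 5. Enantiomeric purity may be lost through slow, poorly face-selective attack of the ortho-alkoxy phenoxide, or through re-ionisation of the product ether by the catalyst. The fallback sets out from 2 and 8 and runs the coupling with the achiral, branched-selective catalyst [Ir(cod)Cl]2/P(OPh)3 (monovalent iridium). This gives racemic 4-{1-[5-formyl-3-methoxy-2-(methoxymethoxy)phenoxy]prop-2-en-1-yl}-2,6-dimethoxyphenyl pivalate F1, which is resolved by preparative HPLC on a chiral stationary phase. 4-{(1R)-1-[5-formyl-3-methoxy-2-(methoxymethoxy)phenoxy]prop-2-en-1-yl}-2,6-dimethoxyphenyl pivalate F2 is set aside, and the (S)-enantiomer is 10, where the route resumes.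

Step 9. The ethylidenation may be incompletely E-selective, giving a hard-to-separate E/Z mixture, or divalent chromium may dimerise the aryl aldehyde reductively before the dichromium reagent has formed. The fallback sets out from 14 and uses a Julia–Kocienski olefination with 5-(ethylsulfonyl)-1-phenyl-1H-tetrazole and KN(SiMe3)2 in DME, −60 °C → rt. The E alkene there arises from sulfone-anion addition, Smiles rearrangement and elimination, and the sequence comes back at 15. No compound outside the list arises (F0).

Further compounds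
F1 | step 5 | racemic 4-{1-[5-formyl-3-methoxy-2-(methoxymethoxy)phenoxy]prop-2-en-1-yl}-2,6-dimethoxyphenyl pivalate | COCOc1c(OC)cc(C=O)cc1OC(c1cc(OC)c(OC(=O)C(C)(C)C)c(OC)c1)C=C
F2 | step 5 | 4-{(1R)-1-[5-formyl-3-methoxy-2-(methoxymethoxy)phenoxy]prop-2-en-1-yl}-2,6-dimethoxyphenyl pivalate | COCOc1c(OC)cc(C=O)cc1O[C@@H](c1cc(OC)c(OC(=O)C(C)(C)C)c(OC)c1)C=C
F3 | step 7 | 4-[(2R,3S)-7-formyl-5-methoxy-3-[(phenylselanyl)methyl]-2,3-dihydro-1,4-benzodioxin-2-yl]-2,6-dimethoxyphenyl pivalate | O=Cc1cc(OC)c2c(c1)O[C@H](c1cc(OC)c(OC(=O)C(C)(C)C)c(OC)c1)[C@@H](C[Se]c1ccccc1)O2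
F0 | step 9 | none | none
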